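**Plan**

- Retrosynthesis: the three MOM ethers are removed first. Ring C is then cut at C3–C4 and at C2–H. This is possible because C4 is an aryl ketone carbon on ring A and C2 carries only H, the ring B aryl group and O1, so both bonds can come from adding a formyl C–H across an O1-bound 1-arylvinyl group.
- The enol ether C2=C3 is traced back to an aryl ester carbonyl (methylenation), the ester C–O bond to a ring A phenol and a ring B benzoic acid, and the three aryl–prenyl bonds and the formyl carbon to simple aromatics.
- Forward, ring A: three successive ortho-lithiations of phloroglucinol tris-MOM ether (prenyl, prenyl, formyl), removal of one ortho MOM group, and masking of the aldehyde as a silylated carbinol.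
- Forward, ring B: a commercial bromocatechol aldehyde is selectively methylated, MOM-protected, prenylated by Stille coupling and oxidised to the acid.
- The halves are joined as an aryl ester, the ester is methylenated, the aldehyde is restored, ring C is closed by rhodium-catalysed hydroacylation and the MOM groups are removed.
- Stereochemistry: the only stereocentre, C2 (S), is created in the ring closure under control of the chiral bisphosphine on rhodium and survives the final acidic deprotection.

Key step: step 16

Abbreviations: MOM = methoxymethyl; prenyl = 3-methylbut-2-en-1-yl; TBS = tert-butyldimethylsilyl.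

Ligand: DTBM-SEGPHOS is used as the enantiomer that leads to 2S; the sense of induction cannot be derived from the substrate alone, and is assigned by a first run.

**Route**

Step 1
Reactants: 1 phloroglucinol (benzene-1,3,5-triol)
Product: 2 1,3,5-tris(methoxymethoxy)benzene
Conditions: NaH (3.3 equiv), MOMCl (3.3 equiv), DMF, 0 °C to rt
Reagents that add atoms: chloromethyl methyl ether (MOMCl), COCCl
Why: Exhaustive Williamson O-alkylation of the symmetrical trisphenoxide should give the tris-MOM ether, whose acetal oxygens later direct every ring metalation.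

Step 2
Reactants: 2 1,3,5-tris(methoxymethoxy)benzene; 3 prenyl bromide (1-bromo-3-methylbut-2-ene)
Product: 5 1,3,5-tris(methoxymethoxy)-2-prenylbenzene, via 2,4,6-tris(methoxymethoxy)phenyllithium 4 (not isolated)
Conditions: n-BuLi, THF, 0 °C; then CuBr·SMe2 (10 mol%), 3, −78 °C to rt
Reagents that add atoms: none
Why: Directed ortho-metalation at a carbon flanked by two MOM-oxy groups, followed by copper-assisted allylic substitution at the primary carbon of the bromide, should install an unrearranged prenyl group.

Step 3
Reactants: 5 1,3,5-tris(methoxymethoxy)-2-prenylbenzene; 3 prenyl bromide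
Product: 7 1,3,5-tris(methoxymethoxy)-2,4-diprenylbenzene, via 2,4,6-tris(methoxymethoxy)-3-prenylphenyllithium 6 (not isolated)
Conditions: n-BuLi, THF, 0 °C; then CuBr·SMe2 (10 mol%), 3, −78 °C to rt
Reagents that add atoms: none
Why: A second directed ortho-metalation and allylic substitution is expected because the two remaining ring hydrogens are equivalent, each lies between two MOM-oxy groups, and coordination-driven ring lithiation should outrun deprotonation of the prenyl CH2.

Step 4
Reactants: 7 1,3,5-tris(methoxymethoxy)-2,4-diprenylbenzene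
Product: 9 2,4,6-tris(methoxymethoxy)-3,5-diprenylbenzaldehyde, via 2,4,6-tris(methoxymethoxy)-3,5-diprenylphenyllithium 8 (not isolated)
Conditions: n-BuLi, THF, 0 °C; DMF, 0 °C to rt; H2O
Reagents that add atoms: N,N-dimethylformamide, CN(C)C=O
Why: A third directed ortho-metalation at the last ring hydrogen and formylation of the aryllithium by DMF should complete the hexasubstituted ring without any regiochemical choice.

Step 5
Reactants: 9 2,4,6-tris(methoxymethoxy)-3,5-diprenylbenzaldehyde
Product: 10 2-hydroxy-4,6-bis(methoxymethoxy)-3,5-diprenylbenzaldehyde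
Conditions: MgBr2·OEt2 (1.5 equiv), Et2O/toluene, 0 °C to rt; then H2O
Reagents that add atoms: none
Why: Chelation-controlled Lewis acid cleavage of a MOM ether ortho to a carbonyl should remove one of the two equivalent ortho groups, after which the magnesium phenoxide–aldehyde chelate blocks activation of the second, while the para MOM ether cannot chelate at all.

Step 6
Reactants: 10 2-hydroxy-4,6-bis(methoxymethoxy)-3,5-diprenylbenzaldehyde
Product: 11 2-(hydroxymethyl)-3,5-bis(methoxymethoxy)-4,6-diprenylphenol
Conditions: NaBH4, THF/MeOH, 0 °C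
Reagents that add atoms: none
Why: Borohydride reduction converts the aldehyde into a carbinol so that it is not methylenated in step 13, and the basic medium avoids ionisation of the electron-rich benzylic alcohol.

Step 7
Reactants: 11 2-(hydroxymethyl)-3,5-bis(methoxymethoxy)-4,6-diprenylphenol
Product: 12 2-(tert-butyldimethylsilyloxymethyl)-3,5-bis(methoxymethoxy)-4,6-diprenylphenol
Conditions: TBSCl (1.1 equiv), imidazole, CH2Cl2, 0 °C
Reagents that add atoms: tert-butyl(chloro)dimethylsilane (TBSCl), CC(C)(C)[Si](C)(C)Cl
Why: Selective silylation of the primary hydroxyl is expected because the phenol is flanked by two ortho substituents, and the silyl ether rules out acyl migration after step 12.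

Step 8
Reactants: 13 3-bromo-4,5-dihydroxybenzaldehyde
Product: 14 3-bromo-5-hydroxy-4-methoxybenzaldehyde
Conditions: MeI (1.1 equiv), Li2CO3 (1.2 equiv), DMF, 40 °C
Reagents that add atoms: iodomethane, CI
Why: Regioselective Williamson methylation should occur at the 4-hydroxyl, since the weak base forms only the monophenoxide of the more acidic OH para to the formyl group.

Step 9
Reactants: 14 3-bromo-5-hydroxy-4-methoxybenzaldehyde
Product: 15 3-bromo-4-methoxy-5-(methoxymethoxy)benzaldehyde
Conditions: MOMCl, iPr2NEt, CH2Cl2, 0 °C to rt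
Reagents that add atoms: chloromethyl methyl ether (MOMCl), COCCl
Why: Standard MOM protection of the remaining phenol gives the same acid-labile acetal used on ring A, so one final operation can remove all three.

Step 10
Reactants: 15 3-bromo-4-methoxy-5-(methoxymethoxy)benzaldehyde; 16 tributyl(prenyl)stannane
Product: 17 4-methoxy-3-(methoxymethoxy)-5-prenylbenzaldehyde
Conditions: Pd(PPh3)4 (5 mol%), DMF, 100 °C
Reagents that add atoms: none
Why: In this Stille coupling zerovalent palladium inserts into the aryl–bromine bond, the stannane transfers the prenyl group through its CH2 carbon, and reductive elimination should give the linear prenyl arene with aldehyde and MOM ether untouched.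

Step 11
Reactants: 17 4-methoxy-3-(methoxymethoxy)-5-prenylbenzaldehyde
Product: 18 4-methoxy-3-(methoxymethoxy)-5-prenylbenzoic acid
Conditions: NaClO2, NaH2PO4, 2-methylbut-2-ene (large excess), t-BuOH/H2O, 0 °C to rt
Reagents that add atoms: sodium chlorite NaClO2, [Na+].[O-]Cl=O
Why: Pinnick oxidation converts the aldehyde into the acid near pH 4, where the MOM ether is stable, and the excess scavenger alkene intercepts hypochlorous acid before it reaches the prenyl double bond.

Step 12
Reactants: 12 2-(tert-butyldimethylsilyloxymethyl)-3,5-bis(methoxymethoxy)-4,6-diprenylphenol; 18 4-methoxy-3-(methoxymethoxy)-5-prenylbenzoic acid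
Product: 19 2-(tert-butyldimethylsilyloxymethyl)-3,5-bis(methoxymethoxy)-4,6-diprenylphenyl 4-methoxy-3-(methoxymethoxy)-5-prenylbenzoate
Conditions: DCC (1.2 equiv), DMAP (0.5 equiv), CH2Cl2, rt
Reagents that add atoms: none
Why: Steglich esterification through the acylpyridinium ion should acylate even this hindered phenol under neutral conditions that spare the MOM and TBS groups, forming the future O1–C2 bond.

Step 13
Reactants: 19 aryl benzoate from step 12
Product: 20 tert-butyl{[2-({1-[4-methoxy-3-(methoxymethoxy)-5-prenylphenyl]ethenyl}oxy)-4,6-bis(methoxymethoxy)-3,5-diprenylphenyl]methoxy}dimethylsilane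
Conditions: Cp2TiMe2 (3 equiv), toluene, 70 °C, dark; filtration through basic alumina
Reagents that add atoms: dimethyltitanocene Cp2TiMe2, C[Ti](C)(C1C=CC=C1)C1C=CC=C1
Why: Petasis methylenation, in which thermally generated titanocene methylidene adds to the ester carbonyl and the oxatitanacyclobutane collapses to the enol ether, is established for aryl benzoates, and the non-acidic reagent leaves the trisubstituted prenyl alkenes, the acetals and the silyl ether alone.

Step 14
Reactants: 20 silyl-protected 1-arylvinyl aryl ether from step 13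
Product: 21 [2-({1-[4-methoxy-3-(methoxymethoxy)-5-prenylphenyl]ethenyl}oxy)-4,6-bis(methoxymethoxy)-3,5-diprenylphenyl]methanol
Conditions: Bu4NF, THF, 0 °C; chromatography on Et3N-deactivated silica
Reagents that add atoms: none
Why: Fluoride-induced desilylation is basic, so it should free the benzylic alcohol without touching the acid-sensitive enol ether or the MOM groups.

Step 15
Reactants: 21 benzylic alcohol from step 14
Product: 22 2-({1-[4-methoxy-3-(methoxymethoxy)-5-prenylphenyl]ethenyl}oxy)-4,6-bis(methoxymethoxy)-3,5-diprenylbenzaldehyde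
Conditions: activated MnO2 (excess), CH2Cl2, rt
Reagents that add atoms: none
Why: Oxidation of an electron-rich benzylic alcohol by MnO2 stops at the aldehyde and runs under neutral heterogeneous conditions, so the enol ether should survive.

Step 16
Reactants: 22 salicylaldehyde 1-arylvinyl ether from step 15
Product: 23 (2S)-2-[4-methoxy-3-(methoxymethoxy)-5-prenylphenyl]-5,7-bis(methoxymethoxy)-6,8-diprenylchroman-4-one
Conditions: [Rh(nbd)2]BF4 (5 mol%), DTBM-SEGPHOS (5.5 mol%), H2 pre-activation then argon purge; 22, 1,2-dichloroethane, 50 °C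
Reagents that add atoms: none
Why: Proposed new method: the cationic monovalent rhodium bisphosphine should add oxidatively into the formyl C–H bond to give an acyl rhodium hydride held at O1, the 1-arylvinyl group should then insert into Rh–H with hydride to C2 and rhodium to the CH2 carbon C3, and C–C reductive elimination from the seven-membered acyl alkyl rhodacycle should form C3–C4. The closest known reaction types are rhodium bisphosphine-catalysed enantioselective intramolecular hydroacylation of 1,1-disubstituted and heteroatom-bound alkenes to five-membered ketones and carbene-catalysed hydroacylations that give chroman-4-ones. Ring C closes in a formal 6-endo-trig mode, both former alkene carbons ending inside the pyranone. The C2 stereocentre is set by the ligand, which selects the alkene face that receives the hydride, and the ligand enantiomer is chosen to give 2S. The step needs endo regioselectivity and freedom from decarbonylation: 1,1-disubstitution makes the opposite insertion pass through a tertiary, aryl- and oxygen-bearing alkyl rhodium whose reductive elimination to a quaternary five-membered ring is slow, and the chelating bisphosphine together with O1 coordination leaves no vacant site for CO extrusion. The trisubstituted prenyl alkenes are too hindered to insert, and the neutral medium leaves the MOM ethers untouched.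

Step 17
Reactants: 23 (2S)-tris-MOM flavanone from step 16
Product: 24 isoamoritin [(2S)-5,7-dihydroxy-2-(3-hydroxy-4-methoxy-5-prenylphenyl)-6,8-diprenylchroman-4-one]
Conditions: 3 M HCl, MeOH, 45 °C
Reagents that add atoms: none
Why: Acid-catalysed acetal exchange with methanol should remove all three MOM groups as dimethoxymethane, and because the medium is acidic the flavanone does not open to the chalcone, so C2 keeps its configuration.

**Compound list**

1 | phloroglucinol (benzene-1,3,5-triol) | Oc1cc(O)cc(O)c1 | starting material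
2 | 1,3,5-tris(methoxymethoxy)benzene | COCOc1cc(OCOC)cc(OCOC)c1 | intermediate
3 | prenyl bromide (1-bromo-3-methylbut-2-ene) | CC(C)=CCBr | starting material
4 | 2,4,6-tris(methoxymethoxy)phenyllithium | [Li]c1c(OCOC)cc(OCOC)cc1OCOC | intermediate (not isolated)
5 | 1,3,5-tris(methoxymethoxy)-2-(3-methylbut-2-enyl)benzene | COCOc1cc(OCOC)c(CC=C(C)C)c(OCOC)c1 | intermediate
6 | 2,4,6-tris(methoxymethoxy)-3-(3-methylbut-2-enyl)phenyllithium | [Li]c1c(OCOC)cc(OCOC)c(CC=C(C)C)c1OCOC | intermediate (not isolated)
7 | 1,3,5-tris(methoxymethoxy)-2,4-bis(3-methylbut-2-enyl)benzene | COCOc1cc(OCOC)c(CC=C(C)C)c(OCOC)c1CC=C(C)C | intermediate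
8 | 2,4,6-tris(methoxymethoxy)-3,5-bis(3-methylbut-2-enyl)phenyllithium | [Li]c1c(OCOC)c(CC=C(C)C)c(OCOC)c(CC=C(C)C)c1OCOC | intermediate (not isolated)
9 | 2,4,6-tris(methoxymethoxy)-3,5-bis(3-methylbut-2-enyl)benzaldehyde | O=Cc1c(OCOC)c(CC=C(C)C)c(OCOC)c(CC=C(C)C)c1OCOC | intermediate
10 | 2-hydroxy-4,6-bis(methoxymethoxy)-3,5-bis(3-methylbut-2-enyl)benzaldehyde | O=Cc1c(O)c(CC=C(C)C)c(OCOC)c(CC=C(C)C)c1OCOC | intermediate
11 | 2-(hydroxymethyl)-3,5-bis(methoxymethoxy)-4,6-bis(3-methylbut-2-enyl)phenol | OCc1c(O)c(CC=C(C)C)c(OCOC)c(CC=C(C)C)c1OCOC | intermediate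
12 | 2-(tert-butyldimethylsilyloxymethyl)-3,5-bis(methoxymethoxy)-4,6-bis(3-methylbut-2-enyl)phenol | CC(C)(C)[Si](C)(C)OCc1c(O)c(CC=C(C)C)c(OCOC)c(CC=C(C)C)c1OCOC | intermediate
13 | 3-bromo-4,5-dihydroxybenzaldehyde | O=Cc1cc(O)c(O)c(Br)c1 | starting material
14 | 3-bromo-5-hydroxy-4-methoxybenzaldehyde | COc1c(O)cc(C=O)cc1Br | intermediate
15 | 3-bromo-4-methoxy-5-(methoxymethoxy)benzaldehyde | COCOc1cc(C=O)cc(Br)c1OC | intermediate
16 | tributyl(3-methylbut-2-enyl)stannane | CCCC[Sn](CCCC)(CCCC)CC=C(C)C | starting material
17 | 4-methoxy-3-(methoxymethoxy)-5-(3-methylbut-2-enyl)benzaldehyde | COCOc1cc(C=O)cc(CC=C(C)C)c1OC | intermediate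
18 | 4-methoxy-3-(methoxymethoxy)-5-(3-methylbut-2-enyl)benzoic acid | COCOc1cc(C(=O)O)cc(CC=C(C)C)c1OC | intermediate
19 | 2-(tert-butyldimethylsilyloxymethyl)-3,5-bis(methoxymethoxy)-4,6-bis(3-methylbut-2-enyl)phenyl 4-methoxy-3-(methoxymethoxy)-5-(3-methylbut-2-enyl)benzoate | COCOc1cc(C(=O)Oc2c(CO[Si](C)(C)C(C)(C)C)c(OCOC)c(CC=C(C)C)c(OCOC)c2CC=C(C)C)cc(CC=C(C)C)c1OC | intermediate
20 | tert-butyl{[2-({1-[4-methoxy-3-(methoxymethoxy)-5-(3-methylbut-2-enyl)phenyl]ethenyl}oxy)-4,6-bis(methoxymethoxy)-3,5-bis(3-methylbut-2-enyl)phenyl]methoxy}dimethylsilane | COCOc1cc(C(=C)Oc2c(CO[Si](C)(C)C(C)(C)C)c(OCOC)c(CC=C(C)C)c(OCOC)c2CC=C(C)C)cc(CC=C(C)C)c1OC | intermediate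
21 | [2-({1-[4-methoxy-3-(methoxymethoxy)-5-(3-methylbut-2-enyl)phenyl]ethenyl}oxy)-4,6-bis(methoxymethoxy)-3,5-bis(3-methylbut-2-enyl)phenyl]methanol | COCOc1cc(C(=C)Oc2c(CO)c(OCOC)c(CC=C(C)C)c(OCOC)c2CC=C(C)C)cc(CC=C(C)C)c1OC | intermediate
22 | 2-({1-[4-methoxy-3-(methoxymethoxy)-5-(3-methylbut-2-enyl)phenyl]ethenyl}oxy)-4,6-bis(methoxymethoxy)-3,5-bis(3-methylbut-2-enyl)benzaldehyde | COCOc1cc(C(=C)Oc2c(C=O)c(OCOC)c(CC=C(C)C)c(OCOC)c2CC=C(C)C)cc(CC=C(C)C)c1OC | intermediate
23 | (2S)-2-[4-methoxy-3-(methoxymethoxy)-5-(3-methylbut-2-enyl)phenyl]-5,7-bis(methoxymethoxy)-6,8-bis(3-methylbut-2-enyl)chroman-4-one | COCOc1cc([C@@H]2CC(=O)c3c(OCOC)c(CC=C(C)C)c(OCOC)c(CC=C(C)C)c3O2)cc(CC=C(C)C)c1OC | intermediate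
24 | isoamoritin, (2S)-5,7-dihydroxy-2-[3-hydroxy-4-methoxy-5-(3-methylbut-2-enyl)phenyl]-6,8-bis(3-methylbut-2-enyl)chroman-4-one | COc1c(O)cc([C@@H]2CC(=O)c3c(O)c(CC=C(C)C)c(O)c(CC=C(C)C)c3O2)cc1CC=C(C)C | target

**Step count and risks**

Total steps: 17. Longest linear sequence: 13 steps (steps 1–7 and 12–17, from 1); the ring B branch (steps 8–11) joins at step 12.

Steps most likely to fail:

1. Step 16 (hydroacylation). The acyl rhodium hydride may lose CO, the alkene may insert in the opposite sense and close a five-membered ring, or face selection may be weak. The fallback uses known chalcone chemistry, sets out from 7 and 17 and returns at 23.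
   - Arene 7 is lithiated to aryllithium 8 as in step 4 and quenched with N-methoxy-N-methylacetamide to give 1-[2,4,6-tris(methoxymethoxy)-3,5-diprenylphenyl]ethanone F1.
   - MgBr2·OEt2 removes one ortho MOM group by chelation to give 1-[2-hydroxy-4,6-bis(methoxymethoxy)-3,5-diprenylphenyl]ethanone F2.
   - Claisen–Schmidt condensation of F2 with aldehyde 17 (KOH, EtOH) gives the (E)-2'-hydroxychalcone F3.
   - Oxa-Michael cyclisation (NaOAc, EtOH, reflux) gives the racemic tris-MOM flavanone F4.
   - Preparative chromatography on a chiral stationary phase separates 23 from its (2R)-enantiomer F5, which base returns to F3 for recycling.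

2. Step 13 (ester methylenation). The hindered aryl ester may be methylenated incompletely, or the enol ether may be hydrolysed during isolation and the two steps that follow. The fallback forms the enol ether by C–O cross-coupling, sets out from 17 and 10 and returns at 22, so that steps 6, 7 and 11–15 are not needed.
   - MeMgBr adds to 17 to give 1-[4-methoxy-3-(methoxymethoxy)-5-prenylphenyl]ethanol F6.
   - MnO2 oxidises F6 to 1-[4-methoxy-3-(methoxymethoxy)-5-prenylphenyl]ethanone F7.
   - KN(SiMe3)2 and PhNTf2 convert F7 into 1-[4-methoxy-3-(methoxymethoxy)-5-prenylphenyl]ethenyl trifluoromethanesulfonate F8.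
   - F8 is coupled with phenol 10 using Pd2(dba)3, 2-(di-tert-butylphosphino)biphenyl and K3PO4 in toluene to give 22 directly.

3. Step 5 (selective MOM removal). Both ortho MOM groups may be cleaved, or the Lewis acid may cyclise a prenyl group onto the freed phenol. The fallback replaces selective deprotection by selective protection, sets out from prenyl bromide 3 and returns at 10, replacing steps 1–5.
   - Commercial 2,4,6-trihydroxybenzaldehyde F9 is C-alkylated twice with 3 in aqueous KOH at 0 °C to give 2,4,6-trihydroxy-3,5-diprenylbenzaldehyde F10, which must be separated from mono- and over-alkylated material.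
   - MOMCl (2 equiv) and iPr2NEt protect the 4-hydroxyl and one ortho hydroxyl, while the hydroxyl hydrogen-bonded to the formyl group stays free, giving 10.

Further compounds
F1 | step 16 | 1-[2,4,6-tris(methoxymethoxy)-3,5-bis(3-methylbut-2-enyl)phenyl]ethanone | CC(=O)c1c(OCOC)c(CC=C(C)C)c(OCOC)c(CC=C(C)C)c1OCOC
F2 | step 16 | 1-[2-hydroxy-4,6-bis(methoxymethoxy)-3,5-bis(3-methylbut-2-enyl)phenyl]ethanone | CC(=O)c1c(O)c(CC=C(C)C)c(OCOC)c(CC=C(C)C)c1OCOC
F3 | step 16 | (E)-1-[2-hydroxy-4,6-bis(methoxymethoxy)-3,5-bis(3-methylbut-2-enyl)phenyl]-3-[4-methoxy-3-(methoxymethoxy)-5-(3-methylbut-2-enyl)phenyl]prop-2-en-1-one | COCOc1cc(/C=C/C(=O)c2c(O)c(CC=C(C)C)c(OCOC)c(CC=C(C)C)c2OCOC)cc(CC=C(C)C)c1OC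
F4 | step 16 | racemic 2-[4-methoxy-3-(methoxymethoxy)-5-(3-methylbut-2-enyl)phenyl]-5,7-bis(methoxymethoxy)-6,8-bis(3-methylbut-2-enyl)chroman-4-one | COCOc1cc(C2CC(=O)c3c(OCOC)c(CC=C(C)C)c(OCOC)c(CC=C(C)C)c3O2)cc(CC=C(C)C)c1OC
F5 | step 16 | (2R)-2-[4-methoxy-3-(methoxymethoxy)-5-(3-methylbut-2-enyl)phenyl]-5,7-bis(methoxymethoxy)-6,8-bis(3-methylbut-2-enyl)chroman-4-one | COCOc1cc([C@H]2CC(=O)c3c(OCOC)c(CC=C(C)C)c(OCOC)c(CC=C(C)C)c3O2)cc(CC=C(C)C)c1OC
F6 | step 13 | racemic 1-[4-methoxy-3-(methoxymethoxy)-5-(3-methylbut-2-enyl)phenyl]ethanol | COCOc1cc(C(C)O)cc(CC=C(C)C)c1OC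
F7 | step 13 | 1-[4-methoxy-3-(methoxymethoxy)-5-(3-methylbut-2-enyl)phenyl]ethanone | COCOc1cc(C(C)=O)cc(CC=C(C)C)c1OC
F8 | step 13 | 1-[4-methoxy-3-(methoxymethoxy)-5-(3-methylbut-2-enyl)phenyl]ethenyl trifluoromethanesulfonate | COCOc1cc(C(=C)OS(=O)(=O)C(F)(F)F)cc(CC=C(C)C)c1OC
F9 | step 5 | 2,4,6-trihydroxybenzaldehyde | O=Cc1c(O)cc(O)cc1O
F10 | step 5 | 2,4,6-trihydroxy-3,5-bis(3-methylbut-2-enyl)benzaldehyde | O=Cc1c(O)c(CC=C(C)C)c(O)c(CC=C(C)C)c1O
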